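**Plan**

- Benzofuran numbering O1, C2, C3, C3a, C4–C7, C7a is used. The retrosynthesis first removes five phenol protecting groups, then cuts the C6–vinyl bond (Mizoroki–Heck), then cuts the dihydrofuran at O1–C2 and C2–C3 in one operation, and last cuts the C3–aryl bond of the precursor.
- Enabling feature: C3 is a diarylmethine on C3a, and both carbons flanking C3a (C4 and C7a) carry oxygen. The unit O1–C7a–C3a–C3 is therefore a masked o-quinone methide whichever oxygen is used, and C2 (an O-bearing benzylic CH) can come from a benzylic sulfonium ylide as a one-carbon nucleophile/electrophile.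
- Forward: bis-Boc aldehyde 3 plus aryllithium 6 gives phenol carbonate 9; vanillyl alcohol gives chiral sulfonium salt 14; 9 plus 14 close the furan ring by [4+1] annulation (C2–C3, then O1–C2); the Heck reaction adds the styryl arm; one methanolysis unmasks all phenols.
- Stereochemistry: C2 comes from the isothiocineole ylide (inverted in the SN2 closure), C3 from the anti-selective addition to the quinone methide in the same step, and the E-alkene from the Heck reaction.

Key step: step 8

Assumption: the facial sense of the isothiocineole ylide toward the quinone methide is taken from its model for additions to C=O and C=N acceptors (attack remote from the gem-dimethyl carbon); if the antipodal ring were favoured, the sulfide from (S)-limonene would be used with no other change.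

Abbreviations: Boc = tert-butoxycarbonyl; TBS = tert-butyldimethylsilyl.

**Step 1**
Reactants: 1 4-bromo-2,6-dimethoxybenzaldehyde
Product: 2 4-bromo-2,6-dihydroxybenzaldehyde
Conditions: BBr3 (3 equiv), CH2Cl2, −78 → 0 °C; H2O
Reagents that add atoms: none
Why: Lewis-acid cleavage of aryl methyl ethers; both methoxy groups are ortho to the formyl group and should be cleaved through the chelated aryloxyborane while the aryl bromide and aldehyde survive at low temperature.

**Step 2**
Reactants: 2 4-bromo-2,6-dihydroxybenzaldehyde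
Product: 3 4-bromo-2,6-bis(Boc-oxy)benzaldehyde
Conditions: Boc2O (2.4 equiv), DMAP (cat.), i-Pr2NEt, THF, 0 °C → rt
Reagents that add atoms: di-tert-butyl dicarbonate (Boc2O), CC(C)(C)OC(=O)OC(=O)OC(C)(C)C
Why: DMAP-catalysed O-acylation should convert both hydrogen-bonded phenols into aryl tert-butyl carbonates, one to serve later as the trigger and the other as the protecting group of the C4 oxygen.

**Step 3**
Reactants: 4 5-bromoresorcinol
Product: 5 1-bromo-3,5-bis(TBS-oxy)benzene
Conditions: TBSCl (2.3 equiv), imidazole, DMF, rt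
Reagents that add atoms: tert-butyldimethylsilyl chloride (TBSCl), CC(C)(C)[Si](C)(C)Cl
Why: Standard phenol silylation gives aryl silyl ethers that tolerate bromine–lithium exchange.

**Step 4**
Reactants: 5 1-bromo-3,5-bis(TBS-oxy)benzene; 3 4-bromo-2,6-bis(Boc-oxy)benzaldehyde
Product: 9 rac-[4-bromo-2-(Boc-oxy)-6-hydroxyphenyl][3,5-bis(TBS-oxy)phenyl]methyl tert-butyl carbonate, via aryllithium 6 (not isolated), via lithium alkoxide 7 (not isolated), via lithium phenoxide 8 (not isolated)
Conditions: n-BuLi (1.0 equiv), THF, −78 °C; cannulate into 3, THF, −78 °C; AcOH, −78 °C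
Reagents that add atoms: none
Why: Bromine–lithium exchange and 1,2-addition of 6 to the aldehyde should outrun attack on the hindered carbonates at −78 °C; alkoxide 7 then takes a Boc group from either equivalent ortho oxygen by O-to-O acyl transfer to give phenoxide 8, which as a lithium salt should not eliminate at this temperature and is protonated cold; the carbinol centre is racemic and is destroyed in step 8.

**Step 5**
Reactants: 10 4-hydroxy-3-methoxybenzyl alcohol (vanillyl alcohol)
Product: 11 tert-butyl [4-(hydroxymethyl)-2-methoxyphenyl] carbonate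
Conditions: Boc2O (1.05 equiv), aq NaOH, n-Bu4NHSO4 (cat.), CH2Cl2, 0 °C
Reagents that add atoms: di-tert-butyl dicarbonate (Boc2O), CC(C)(C)OC(=O)OC(=O)OC(C)(C)C
Why: Phase-transfer O-acylation (Schotten–Baumann type) should be chemoselective because only the phenoxide reacts with Boc2O and the neutral benzylic alcohol does not without an acyl-transfer catalyst.

**Step 6**
Reactants: 11 tert-butyl [4-(hydroxymethyl)-2-methoxyphenyl] carbonate
Product: 12 tert-butyl [4-(bromomethyl)-2-methoxyphenyl] carbonate
Conditions: CBr4, PPh3, CH2Cl2, 0 °C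
Reagents that add atoms: carbon tetrabromide, BrC(Br)(Br)Br
Why: Appel bromination converts the primary benzylic alcohol into the bromide under neutral conditions that leave the acid-labile aryl carbonate intact.

**Step 7**
Reactants: 12 tert-butyl [4-(bromomethyl)-2-methoxyphenyl] carbonate; 13 (1R,4R,5R)-4,7,7-trimethyl-6-thiabicyclo[3.2.1]octane (isothiocineole from (R)-limonene)
Product: 14 (1R,4R,5R,6R)-6-[4-(Boc-oxy)-3-methoxybenzyl]-4,7,7-trimethyl-6-thiabicyclo[3.2.1]octan-6-ium tetrafluoroborate (benzyl group exo on sulfur)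
Conditions: NaBF4 (aq, excess), CH2Cl2, rt
Reagents that add atoms: sodium tetrafluoroborate, [Na+].F[B-](F)(F)F
Why: SN2 S-alkylation at the exo lone pair (the endo pair is shielded by the three-carbon bridge) should give one sulfonium diastereomer, and bromide-to-tetrafluoroborate exchange in the two-phase system suppresses the reverse dealkylation.

**Step 8**
Reactants: 9 rac-[4-bromo-2-(Boc-oxy)-6-hydroxyphenyl][3,5-bis(TBS-oxy)phenyl]methyl tert-butyl carbonate; 14 isothiocineole-derived benzylic sulfonium tetrafluoroborate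
Product: 19 tert-butyl (2S,3S)-6-bromo-2-[4-(Boc-oxy)-3-methoxyphenyl]-3-[3,5-bis(TBS-oxy)phenyl]-2,3-dihydro-1-benzofuran-4-yl carbonate, via sulfonium ylide 15 (not isolated), via potassium phenoxide 16 (not isolated), via o-quinone methide 17 (not isolated), via betaine 18 (not isolated)
Conditions: 14 (1.3 equiv), KN(SiMe3)2 (1.3 equiv), THF–CH2Cl2, −78 °C; then 9 premixed with KN(SiMe3)2 (1.0 equiv), THF, −78 → −20 °C
Reagents that add atoms: none
Why: Proposed new method: KN(SiMe3)2 turns 14 into the semi-stabilised benzylic ylide 15 and 9 into phenoxide 16, which expels tert-butyl carbonate (E1cB) to give o-quinone methide 17; 15 adds to the exocyclic methide carbon of 17 (conjugate addition driven by rearomatisation, forming C2–C3) to give betaine 18, whose phenoxide oxygen displaces the sulfide at the benzylic carbon and so forms O1–C2. The closest known reaction types are the base-mediated [4+1] annulation of o-quinone methides with carbonyl-stabilised sulfonium ylides to trans-2,3-dihydrobenzofurans and the asymmetric epoxidation or aziridination with benzylic ylides of isothiocineole, so the untested element is a semi-stabilised chiral aryl ylide as the one-carbon partner of an o-quinone methide. The dihydrofuran is the only ring closed, in a 5-exo-tet SN2 O-alkylation with inversion at C2. C2 is controlled by the sulfide (single exo S-benzyl sulfonium diastereomer, ylide aryl turned away from the gem-dimethyl carbon, attack of 17 on the ylide face remote from that carbon gives the R sulfonium carbon of 18, inverted to 2S on closure), and C3 is set in the same C–C bond formation through the anti betaine, whose closing conformer holds the two aryl groups on opposite faces of the new ring (trans, 3S). The step needs 1,4-regioselectivity (secured by aromatisation of the dioxygenated ring), a single quinone methide (secured because both carbons flanking C3a bear oxygen, the second staying as its Boc carbonate), SN2 rather than SN1 loss of the sulfide (secured by the electron-poor carbonate para to the sulfonium carbon) and anti over syn betaine formation, any cis isomer being a separable diastereomer that should be removed before deprotection.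

**Step 9**
Reactants: 19 tert-butyl (2S,3S)-6-bromo-2-[4-(Boc-oxy)-3-methoxyphenyl]-3-[3,5-bis(TBS-oxy)phenyl]-2,3-dihydro-1-benzofuran-4-yl carbonate; 20 4-ethenyl-2-methoxyphenyl acetate (4-acetoxy-3-methoxystyrene)
Product: 21 4-{(E)-2-[(2S,3S)-4-(Boc-oxy)-2-[4-(Boc-oxy)-3-methoxyphenyl]-3-[3,5-bis(TBS-oxy)phenyl]-2,3-dihydro-1-benzofuran-6-yl]ethenyl}-2-methoxyphenyl acetate
Conditions: Pd(P(t-Bu)3)2 (5 mol %), Cy2NMe (1.5 equiv), 1,4-dioxane, 70 °C
Reagents that add atoms: none
Why: Mizoroki–Heck reaction; oxidative addition of the aryl bromide to zerovalent palladium, syn-carbopalladation at the terminal alkene carbon and syn-β-hydride elimination should give the E-stilbene with the carbonates, silyl ethers, acetate and both stereocentres untouched.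

**Step 10**
Reactants: 21 fully protected stilbene
Product: 22 bisisorhapontigenin B, (2S,3S)-3-(3,5-dihydroxyphenyl)-2-(4-hydroxy-3-methoxyphenyl)-6-[(E)-2-(4-hydroxy-3-methoxyphenyl)ethenyl]-2,3-dihydro-1-benzofuran-4-ol
Conditions: K2CO3 (cat.), MeOH–THF (3:1), argon, rt → 40 °C; then AcOH
Reagents that add atoms: none
Why: Base-catalysed methanolysis (transesterification) should remove the acetate and both aryl carbonates and cleave the two aryl silyl ethers; C3–H is not acidic and any reversible opening at C2 through the para-phenoxide can only return the trans ring, so both stereocentres should persist.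

**Compound list**

1 | 4-bromo-2,6-dimethoxybenzaldehyde | COc1cc(Br)cc(OC)c1C=O | starting material
2 | 4-bromo-2,6-dihydroxybenzaldehyde | O=Cc1c(O)cc(Br)cc1O | intermediate
3 | 4-bromo-2,6-bis(Boc-oxy)benzaldehyde | O=Cc1c(OC(=O)OC(C)(C)C)cc(Br)cc1OC(=O)OC(C)(C)C | intermediate
4 | 5-bromoresorcinol | Oc1cc(O)cc(Br)c1 | starting material
5 | 1-bromo-3,5-bis(TBS-oxy)benzene | CC(C)(C)[Si](C)(C)Oc1cc(Br)cc(O[Si](C)(C)C(C)(C)C)c1 | intermediate
6 | [3,5-bis(TBS-oxy)phenyl]lithium | [Li]c1cc(O[Si](C)(C)C(C)(C)C)cc(O[Si](C)(C)C(C)(C)C)c1 | intermediate (not isolated)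
7 | lithium alkoxide of the aldehyde adduct (both aryl carbonates intact, racemic) | [Li]OC(c1cc(O[Si](C)(C)C(C)(C)C)cc(O[Si](C)(C)C(C)(C)C)c1)c1c(OC(=O)OC(C)(C)C)cc(Br)cc1OC(=O)OC(C)(C)C | intermediate (not isolated)
8 | lithium phenoxide after O-to-O Boc transfer (lithium salt of 9) | [Li]Oc1cc(Br)cc(OC(=O)OC(C)(C)C)c1C(OC(=O)OC(C)(C)C)c1cc(O[Si](C)(C)C(C)(C)C)cc(O[Si](C)(C)C(C)(C)C)c1 | intermediate (not isolated)
9 | rac-[4-bromo-2-(Boc-oxy)-6-hydroxyphenyl][3,5-bis(TBS-oxy)phenyl]methyl tert-butyl carbonate | Oc1cc(Br)cc(OC(=O)OC(C)(C)C)c1C(OC(=O)OC(C)(C)C)c1cc(O[Si](C)(C)C(C)(C)C)cc(O[Si](C)(C)C(C)(C)C)c1 | intermediate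
10 | 4-hydroxy-3-methoxybenzyl alcohol (vanillyl alcohol) | COc1cc(CO)ccc1O | starting material
11 | tert-butyl [4-(hydroxymethyl)-2-methoxyphenyl] carbonate | COc1cc(CO)ccc1OC(=O)OC(C)(C)C | intermediate
12 | tert-butyl [4-(bromomethyl)-2-methoxyphenyl] carbonate | COc1cc(CBr)ccc1OC(=O)OC(C)(C)C | intermediate
13 | (1R,4R,5R)-4,7,7-trimethyl-6-thiabicyclo[3.2.1]octane (isothiocineole) | C[C@@H]1CC[C@@H]2C[C@H]1SC2(C)C | starting material
14 | (1R,4R,5R,6R)-6-[4-(Boc-oxy)-3-methoxybenzyl]-4,7,7-trimethyl-6-thiabicyclo[3.2.1]octan-6-ium tetrafluoroborate | C[C@@H]1CC[C@@H]2C[C@H]1[S@@+](Cc1ccc(OC(=O)OC(C)(C)C)c(OC)c1)C2(C)C.F[B-](F)(F)F | intermediate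
15 | sulfonium ylide of 14 (benzylic carbanion on sulfur) | C[C@@H]1CC[C@@H]2C[C@H]1[S@@+]([CH-]c1ccc(OC(=O)OC(C)(C)C)c(OC)c1)C2(C)C | intermediate (not isolated)
16 | potassium phenoxide of 9 | [K+].[O-]c1cc(Br)cc(OC(=O)OC(C)(C)C)c1C(OC(=O)OC(C)(C)C)c1cc(O[Si](C)(C)C(C)(C)C)cc(O[Si](C)(C)C(C)(C)C)c1 | intermediate (not isolated)
17 | o-quinone methide: 4-bromo-6-[3,5-bis(TBS-oxy)benzylidene]-5-(Boc-oxy)cyclohexa-2,4-dien-1-one (exocyclic geometry not fixed) | O=C1C=C(Br)C=C(OC(=O)OC(C)(C)C)C1=Cc1cc(O[Si](C)(C)C(C)(C)C)cc(O[Si](C)(C)C(C)(C)C)c1 | intermediate (not isolated)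
18 | anti betaine: phenoxide with (R)-sulfonium carbon and (S)-diarylmethine carbon | C[C@@H]1CC[C@@H]2C[C@H]1[S@@+]([C@@H](c1ccc(OC(=O)OC(C)(C)C)c(OC)c1)[C@@H](c1cc(O[Si](C)(C)C(C)(C)C)cc(O[Si](C)(C)C(C)(C)C)c1)c1c([O-])cc(Br)cc1OC(=O)OC(C)(C)C)C2(C)C | intermediate (not isolated)
19 | tert-butyl (2S,3S)-6-bromo-2-[4-(Boc-oxy)-3-methoxyphenyl]-3-[3,5-bis(TBS-oxy)phenyl]-2,3-dihydro-1-benzofuran-4-yl carbonate | Brc1cc(OC(=O)OC(C)(C)C)c2c(c1)O[C@H](c1ccc(OC(=O)OC(C)(C)C)c(OC)c1)[C@H]2c1cc(O[Si](C)(C)C(C)(C)C)cc(O[Si](C)(C)C(C)(C)C)c1 | intermediate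
20 | 4-ethenyl-2-methoxyphenyl acetate | C=Cc1ccc(OC(C)=O)c(OC)c1 | starting material
21 | fully protected stilbene (two Boc carbonates, two TBS ethers, one acetate; 2S,3S; E) | COc1cc(/C=C/c2cc(OC(=O)OC(C)(C)C)c3c(c2)O[C@H](c2ccc(OC(=O)OC(C)(C)C)c(OC)c2)[C@H]3c2cc(O[Si](C)(C)C(C)(C)C)cc(O[Si](C)(C)C(C)(C)C)c2)ccc1OC(C)=O | intermediate
22 | bisisorhapontigenin B | COc1cc(/C=C/c2cc(O)c3c(c2)O[C@H](c2ccc(O)c(OC)c2)[C@H]3c2cc(O)cc(O)c2)ccc1O | target

**Totals**

Total step count: 10. Longest linear sequence: 6 steps (1 → 2 → 3 → 9 → 19 → 21 → 22, or 10 → 11 → 12 → 14 → 19 → 21 → 22).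

**Steps most likely to fail**

Step 8 (key step, beyond established precedent). The ylide may decompose before the quinone methide is released. The two faces of the methide carbon may be poorly discriminated, giving the syn betaine and the cis ring. Partial SN1 loss of the sulfide would erode enantiopurity, and the sense of induction may be opposite to the model. The fallback uses known reaction types, sets out from 11 and 9, and returns at 19. Alcohol 11 is oxidised with MnO2 (CH2Cl2) to tert-butyl (4-formyl-2-methoxyphenyl) carbonate F1. Quinone methide 17, released from 9 through 16 with K2CO3, is intercepted by the acyl-anion equivalent formed from F1 and a thiazolium carbene precatalyst (carbene-catalysed umpolung acylation of o-quinone methides) to give the racemic diaryl ketone F2. Its doubly benzylic α-centre epimerises readily, so asymmetric transfer hydrogenation with dynamic kinetic resolution (RuCl[(R,R)-TsDPEN](p-cymene), HCO2H–Et3N) should give the hydroxy phenol F3 as one stereoisomer. Mitsunobu cycloetherification (PPh3, DIAD, THF) then forms O1–C2 by 5-exo-tet displacement with inversion and gives 19.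

Step 4. The aryllithium may attack the carbonate carbonyls, bromine–lithium scrambling may occur, and 9 may eliminate and oligomerise during isolation. The fallback sets out from 5 and 3 and returns at 16. Bromide 5 is converted (n-BuLi, B(Oi-Pr)3, then aqueous acid) into [3,5-bis(TBS-oxy)phenyl]boronic acid F4. Neutral rhodium-catalysed 1,2-addition of F4 to aldehyde 3 ([Rh(OH)(cod)]2, dioxane–H2O) should give the bench-stable carbinol F5 with both carbonates in place. Under the base of step 8, F5 forms the potassium alkoxide F6, which by O-to-O Boc transfer becomes phenoxide 16, and the route continues unchanged.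

Step 10. The phenoxide of the C2 aryl group may open the dihydrofuran under base, the polyphenolate stilbene may autoxidise, and silyl cleavage may stay incomplete. The fallback sets out from 19 and returns at 22, moving the C–C coupling to the end. The four protecting groups of 19, which has no stilbene, are removed by the same methanolysis to give the tetraphenol bromide F7. A Heck reaction of F7 with commercial 2-methoxy-4-vinylphenol (Pd(P(t-Bu)3)2, Cy2NMe, dioxane) then gives 22 directly, so no deprotection follows formation of the stilbene.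

**Further compounds**

F1 | step 8 | tert-butyl (4-formyl-2-methoxyphenyl) carbonate | COc1cc(C=O)ccc1OC(=O)OC(C)(C)C
F2 | step 8 | rac-2-[4-bromo-2-(Boc-oxy)-6-hydroxyphenyl]-2-[3,5-bis(TBS-oxy)phenyl]-1-[4-(Boc-oxy)-3-methoxyphenyl]ethan-1-one | O=C(c1ccc(OC(=O)OC(C)(C)C)c(OC)c1)C(c1cc(O[Si](C)(C)C(C)(C)C)cc(O[Si](C)(C)C(C)(C)C)c1)c1c(O)cc(Br)cc1OC(=O)OC(C)(C)C
F3 | step 8 | (1R,2S)-2-[4-bromo-2-(Boc-oxy)-6-hydroxyphenyl]-2-[3,5-bis(TBS-oxy)phenyl]-1-[4-(Boc-oxy)-3-methoxyphenyl]ethan-1-ol | O[C@@H](c1ccc(OC(=O)OC(C)(C)C)c(OC)c1)[C@@H](c1cc(O[Si](C)(C)C(C)(C)C)cc(O[Si](C)(C)C(C)(C)C)c1)c1c(O)cc(Br)cc1OC(=O)OC(C)(C)C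
F4 | step 4 | [3,5-bis(TBS-oxy)phenyl]boronic acid | OB(O)c1cc(O[Si](C)(C)C(C)(C)C)cc(O[Si](C)(C)C(C)(C)C)c1
F5 | step 4 | rac-[4-bromo-2,6-bis(Boc-oxy)phenyl][3,5-bis(TBS-oxy)phenyl]methanol | OC(c1cc(O[Si](C)(C)C(C)(C)C)cc(O[Si](C)(C)C(C)(C)C)c1)c1c(OC(=O)OC(C)(C)C)cc(Br)cc1OC(=O)OC(C)(C)C
F6 | step 4 | potassium alkoxide of F5 | [K+].[O-]C(c1cc(O[Si](C)(C)C(C)(C)C)cc(O[Si](C)(C)C(C)(C)C)c1)c1c(OC(=O)OC(C)(C)C)cc(Br)cc1OC(=O)OC(C)(C)C
F7 | step 10 | (2S,3S)-6-bromo-3-(3,5-dihydroxyphenyl)-2-(4-hydroxy-3-methoxyphenyl)-2,3-dihydro-1-benzofuran-4-ol | Brc1cc(O)c2c(c1)O[C@H](c1ccc(O)c(OC)c1)[C@H]2c1cc(O)cc(O)c1
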